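The readings are calculated for substances that don't exist.

One thing stays put across our runs: the share of the charge turned to target per minute. Starting material went from 0.30 M to 0.66 M, yet the opening rate reads 0.0840 min⁻¹ on Thursday, 0.0740 min⁻¹ on Tuesday and 0.0800 min⁻¹ on Friday. So, as read, the opening rate of target formation is first order in starting material at fixed partner.

| flask | starting material | partner | second substrate | third substrate | protic impurity | remark | time |
|---|---|---|---|---|---|---|---|
| Thursday's | 0.30 M | 0.36 M | 0.30 M | 0.30 M | 0.060 M | run made earlier |  |
| Tuesday's | 0.42 M | 0.36 M | 0.30 M | 0.30 M | 0.060 M | run made earlier |  |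
| Friday's | 0.66 M | 0.36 M | 0.30 M | 0.30 M | 0.060 M | run made earlier |  |
| north-east | 0.30 M (fed, over 2.5 min) | 0.360 M | 0.300 M | 0.300 M | 0.0600 M | all else is in the flask from the start; the feed brings no volume worth counting | 4.0 min |
| north | 0.30 M | 0.360 M | 0.300 M | 0.300 M | 0.0600 M | everything together at the start | 4.0 min |
| south | 0.30 M | 0.360 M | 0.300 M | 0.300 M (fed, over 2.5 min) | 0.0600 M | all else is in the flask from the start; the feed brings no volume worth counting | 4.0 min |

| run | time / min | target / % |
|---|---|---|
| Thursday's | 1.00 | 8.4 |
| Thursday's | 2.00 | 13.0 |
| Thursday's | 3.00 | 15.6 |
| Thursday's | 4.00 | 19.3 |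
| Tuesday's | 1.00 | 7.4 |
| Tuesday's | 2.00 | 13.3 |
| Tuesday's | 3.00 | 14.8 |
| Tuesday's | 4.00 | 17.2 |
| Friday's | 0.500 | 4.0 |
| Friday's | 1.33 | 9.2 |
| Friday's | 2.50 | 13.4 |
| Friday's | 4.00 | 16.7 |

(standard deviation of a reading: 0.5 percentage points)

1. which flask leads in amount of target, in percent of the starting material charged ("all alike" within 1.5 percentage points) (north-east / north / south / all alike)
2. how much target is there at the end, in percent of the starting material charged: north-east
3. how much target is there at the end, in percent of the starting material charged: north
4. how much target is there at the end, in percent of the starting material charged: south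

- a reading or a percentage of target counts all its forms, free or not

Thursday's rate falls to 0.0370 min⁻¹ in the last minute, a factor of 0.440 as read. Counting the target formed, use of starting material accounts for a fall to 80.7% of the opening rate. That leaves a factor of 0.546 for some unseen brake, a smaller factor than that use.

Added up, the slowing leaves a frozen rate, the mean share of the charge turned to target per minute in the flask, of 0.0483 min⁻¹. That is 0.575 of the opening rate.

We freeze this rate and multiply it by the mean time the charge spends in the flask. In north and south, starting material is present from the start, so both get 19.3%. The runs held third substrate fixed, so this reckoning cannot separate them. In north-east, a steady feed arrives on average at 1.25 min, leaving 2.75 min in the flask and giving 13.3%.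

The forecast leads with north and gives north-east 11.5%, north 18.6% and south 17.5%, calling south “a guess near north”, while our north-east is higher.

The flasks give south 20.2%, north 18.5% and north-east 13.1%, so south leads.

    second substrate + target ⇌ idle adduct, settled at all times (K = 4.50 M⁻¹)
    second substrate + partner → second product (k = 0.00320 M⁻¹ s⁻¹)
    third substrate + partner → third product (k = 0.00890 M⁻¹ s⁻¹)
    third substrate + protic impurity → quenched substrate (k = 0.0700 M⁻¹ s⁻¹)
    starting material + partner → target (k = 0.00500 M⁻¹ s⁻¹)
    target ⇌ isomer of the product (K = 0.850, k = 0.00790 s⁻¹)

At the end, south retains 58.1% of its third substrate and 44.7% of its partner, while north retains 47.9% and 40.1%. North-east's yield per minute of mean time in the flask is 0.0476 min⁻¹, beside the frozen 0.0483 min⁻¹. For the same feed with 0.90 M of partner, we scale the frozen rate by the partner charge. That gives 33.2%, and this flask holds 29.7%.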